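**Retrosynthetic overview**
1. Target ⇒ its 4-O-benzyl ether (hydrogenolysis last) ⇒ the corresponding terminal alkene (vinyl → CH2OH by ozonolysis/NaBH4), a threo-1-aryl-2-aryloxybut-3-en-1-ol.
2. Key disconnection C7–C8: 4-(benzyloxy)-3,5-dimethoxybenzaldehyde (C7, electrophile) plus a (Z)-γ-aryloxyallyl-diisopinocampheylborane. Its oxygen-bearing carbon C8, by nature an electrophilic centre, reacts as an α-oxy carbanion (d1 synthon, taken from a metallated allyl ether, the classical homoenolate-type anion). This one step makes the C–C bond and sets both stereocentres (syn, 7R,8R).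
3. The allylborane comes from the O-allyl ether of dihydrosinapyl alcohol, carried with its hydroxyl unprotected as the lithium alkoxide; allyl bromide supplies C8 and C9.
4. Dihydrosinapyl alcohol ⇐ methoxyeugenol by hydroboration–oxidation.
5. No ring is formed: aromatic ring A is bought as the aldehyde, ring B as methoxyeugenol.

Assumption: the target is read as the threo isomer, both stereocentres R (C7 = benzylic carbinol carbon, C8 = aryloxy-bearing carbon, C9 = CH2OH carbon); methoxyeugenol and 4-(benzyloxy)-3,5-dimethoxybenzaldehyde are taken as inexpensive catalogue compounds.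

Chiral reagent of step 3: (−)-Ipc2BOMe, (−)-B-methoxydiisopinocampheylborane (Ipc = isopinocampheyl, from (+)-α-pinene), SMILES COB([C@@H]1C[C@@H]2C[C@H]([C@H]1C)C2(C)C)[C@@H]1C[C@@H]2C[C@H]([C@H]1C)C2(C)C. The facial sense is assigned by analogy with Brown allyl- and alkoxyallylborations using this reagent (Si-face attack on the aldehyde).

**Route**

Step 1
Reactants: 1 4-allyl-2,6-dimethoxyphenol (methoxyeugenol)
Product: 3 4-(3-hydroxypropyl)-2,6-dimethoxyphenol (dihydrosinapyl alcohol), via bis(9-BBN) adduct 2 (not isolated)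
Conditions: 9-BBN (2.3 equiv), THF, 0 °C → rt; then NaBO3·4H2O, H2O, rt
Reagents that add atoms: sodium perborate tetrahydrate (NaBO3·4H2O, source of the new oxygen), [Na+].[Na+].O[B-]1(O)OO[B-](O)(O)OO1
Why: Hydroboration–oxidation: bulky 9-BBN places boron on the terminal carbon of the allyl group (the phenol is masked in the flask as its O-boryl ether with loss of H2), and perborate converts C–B to C–OH mildly enough to spare the electron-rich phenol; no stereocentre is formed.

Step 2
Reactants: 3 4-(3-hydroxypropyl)-2,6-dimethoxyphenol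
Product: 4 3-[3,5-dimethoxy-4-(prop-2-en-1-yloxy)phenyl]propan-1-ol
Conditions: allyl bromide (1.2 equiv), K2CO3 (1.5 equiv), acetone, reflux
Reagents that add atoms: allyl bromide (3-bromoprop-1-ene), C=CCBr
Why: Williamson ether synthesis: K2CO3 deprotonates only the phenol (pKa about 10 against about 16 for the alcohol) and the phenoxide displaces bromide by SN2; no stereocentre is formed.

Step 3
Reactants: 4 3-[3,5-dimethoxy-4-(prop-2-en-1-yloxy)phenyl]propan-1-ol; 5 4-(benzyloxy)-3,5-dimethoxybenzaldehyde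
Product: 10 (1R,2R)-1-[4-(benzyloxy)-3,5-dimethoxyphenyl]-2-[4-(3-hydroxypropyl)-2,6-dimethoxyphenoxy]but-3-en-1-ol, via dilithio oxyallyl species 6 (not isolated), via methoxyborate ate complex 7 (not isolated), via Z-aryloxyallylborane 8 (not isolated), via borinate adduct 9 (not isolated)
Conditions: 4 (1.2 equiv), s-BuLi (2.5 equiv), THF, −78 °C; (−)-Ipc2BOMe (1.3 equiv), −78 °C; BF3·OEt2 (3.3 equiv), then 5 (1.0 equiv), −78 °C → rt; then 3 M NaOH, 30% H2O2, rt
Reagents that add atoms: none
Why: Proposed new method: a Brown-type (Z)-γ-alkoxyallylboration run on the fully elaborated aryl allyl ether with its free hydroxyl carried as a spectator lithium alkoxide; the first equivalent of s-BuLi makes the alkoxide and the second removes an allylic O–CH2 proton (acidified by the aryloxy oxygen, lithium held by the ether and flanking methoxy oxygens) to give the internally chelated Z-oxyallyl anion 6, which is borylated at the γ-carbon (7), freed of methoxide by BF3·OEt2 (which also ties up the side-chain alkoxide, 8) and adds to aldehyde 5 through a closed chair Zimmerman–Traxler transition state with the aldehyde aryl equatorial and the aryloxy group axial, so that the oxygen-bearing carbon, acting with reversed polarity as an α-oxy carbanion, bonds to the carbonyl carbon with syn (threo) relative configuration while the Ipc groups from (+)-α-pinene direct attack to the Si face of the aldehyde, giving (1R,2R); the closest known chemistry is the asymmetric γ-alkoxyallylboration of aldehydes with the lithiated methyl, methoxymethyl and p-methoxyphenyl allyl ethers.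

Step 4
Reactants: 10 (1R,2R)-1-[4-(benzyloxy)-3,5-dimethoxyphenyl]-2-[4-(3-hydroxypropyl)-2,6-dimethoxyphenoxy]but-3-en-1-ol
Product: 13 (1R,2R)-1-[4-(benzyloxy)-3,5-dimethoxyphenyl]-2-[4-(3-hydroxypropyl)-2,6-dimethoxyphenoxy]propane-1,3-diol, via ozonide 11 (not isolated), via aldehyde 12 (not isolated)
Conditions: O3, CH2Cl2, −78 °C (stopped at the Sudan Red 7B end point); then NaBH4 (6 equiv), MeOH, −78 → 0 °C
Reagents that add atoms: ozone, [O-][O+]=O
Why: Ozonolysis with reductive work-up: the isolated terminal alkene reacts with ozone far faster than the alkoxyarenes or the benzyl ether, and NaBH4 reduces the ozonide through aldehyde 12 straight to the primary alcohol in the cold, so the epimerisable α-aryloxy aldehyde never accumulates and both stereocentres are kept (descriptors stay R,R).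

Step 5
Reactants: 13 (1R,2R)-1-[4-(benzyloxy)-3,5-dimethoxyphenyl]-2-[4-(3-hydroxypropyl)-2,6-dimethoxyphenoxy]propane-1,3-diol
Product: 14 (1R,2R)-1-(4-hydroxy-3,5-dimethoxyphenyl)-2-[4-(3-hydroxypropyl)-2,6-dimethoxyphenoxy]propane-1,3-diol (the target)
Conditions: H2 (1 atm), 10% Pd/C, EtOAc/EtOH, rt, stopped at full conversion
Reagents that add atoms: none
Why: Hydrogenolysis of the benzyl aryl ether over Pd/C under neutral conditions is much faster than cleavage of the free benzylic C–OH or the alkyl aryl ether, and no bond to either stereocentre is touched.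

**Compound list**

1 | 4-allyl-2,6-dimethoxyphenol (methoxyeugenol) | COc1cc(CC=C)cc(OC)c1O | starting material
2 | 9-{3-[4-(9-borabicyclo[3.3.1]nonan-9-yloxy)-3,5-dimethoxyphenyl]propyl}-9-borabicyclo[3.3.1]nonane (bis(9-BBN) adduct) | COc1cc(CCCB2C3CCCC2CCC3)cc(OC)c1OB1C2CCCC1CCC2 | intermediate
3 | 4-(3-hydroxypropyl)-2,6-dimethoxyphenol (dihydrosinapyl alcohol) | COc1cc(CCCO)cc(OC)c1O | intermediate
4 | 3-[3,5-dimethoxy-4-(prop-2-en-1-yloxy)phenyl]propan-1-ol | COc1cc(CCCO)cc(OC)c1OCC=C | intermediate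
5 | 4-(benzyloxy)-3,5-dimethoxybenzaldehyde | COc1cc(C=O)cc(OC)c1OCc1ccccc1 | starting material
6 | lithium 3-{4-[(1Z)-3-lithioprop-1-en-1-yl]oxy-3,5-dimethoxyphenyl}propan-1-olate (delocalised oxyallyl anion drawn in its γ-lithio form) | [Li]C/C=C\Oc1c(OC)cc(CCCO[Li])cc1OC | intermediate
7 | lithium methoxy{(2Z)-3-[4-(3-lithiooxypropyl)-2,6-dimethoxyphenoxy]prop-2-en-1-yl}bis(isopinocampheyl)borate | [Li+].CO[B-](C/C=C\Oc1c(OC)cc(CCCO[Li])cc1OC)([C@@H]1C[C@@H]2C[C@H]([C@H]1C)C2(C)C)[C@@H]1C[C@@H]2C[C@H]([C@H]1C)C2(C)C | intermediate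
8 | {(2Z)-3-[2,6-dimethoxy-4-(3-oxypropyl)phenoxy]prop-2-en-1-yl}bis(isopinocampheyl)borane, side-chain oxygen held as lithium alkoxytrifluoroborate | [Li+].F[B-](F)(F)OCCCc1cc(OC)c(O/C=C\CB([C@@H]2C[C@@H]3C[C@H]([C@H]2C)C3(C)C)[C@@H]2C[C@@H]3C[C@H]([C@H]2C)C3(C)C)c(OC)c1 | intermediate
9 | O-bis(isopinocampheyl)boryl ether (borinate) of 10, side-chain oxygen held as lithium alkoxytrifluoroborate | [Li+].COc1cc([C@@H](OB([C@@H]3C[C@@H]4C[C@H]([C@H]3C)C4(C)C)[C@@H]3C[C@@H]4C[C@H]([C@H]3C)C4(C)C)[C@@H](C=C)Oc2c(OC)cc(CCCO[B-](F)(F)F)cc2OC)cc(OC)c1OCc1ccccc1 | intermediate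
10 | (1R,2R)-1-[4-(benzyloxy)-3,5-dimethoxyphenyl]-2-[4-(3-hydroxypropyl)-2,6-dimethoxyphenoxy]but-3-en-1-ol | COc1cc([C@@H](O)[C@@H](C=C)Oc2c(OC)cc(CCCO)cc2OC)cc(OC)c1OCc1ccccc1 | intermediate
11 | (1R,2S)-1-[4-(benzyloxy)-3,5-dimethoxyphenyl]-2-[4-(3-hydroxypropyl)-2,6-dimethoxyphenoxy]-2-(1,2,4-trioxolan-3-yl)ethan-1-ol (ozonide, mixture at the trioxolane carbon) | COc1cc([C@@H](O)[C@@H](C3OCOO3)Oc2c(OC)cc(CCCO)cc2OC)cc(OC)c1OCc1ccccc1 | intermediate
12 | (2S,3R)-3-[4-(benzyloxy)-3,5-dimethoxyphenyl]-3-hydroxy-2-[4-(3-hydroxypropyl)-2,6-dimethoxyphenoxy]propanal | COc1cc([C@@H](O)[C@@H](C=O)Oc2c(OC)cc(CCCO)cc2OC)cc(OC)c1OCc1ccccc1 | intermediate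
13 | (1R,2R)-1-[4-(benzyloxy)-3,5-dimethoxyphenyl]-2-[4-(3-hydroxypropyl)-2,6-dimethoxyphenoxy]propane-1,3-diol | COc1cc([C@@H](O)[C@@H](CO)Oc2c(OC)cc(CCCO)cc2OC)cc(OC)c1OCc1ccccc1 | intermediate
14 | (1R,2R)-1-(4-hydroxy-3,5-dimethoxyphenyl)-2-[4-(3-hydroxypropyl)-2,6-dimethoxyphenoxy]propane-1,3-diol | COc1cc([C@@H](O)[C@@H](CO)Oc2c(OC)cc(CCCO)cc2OC)cc(OC)c1O | target

**Step count and risks**

Total step count: 5. Longest linear sequence: 5 (1 → 3 → 4 → 10 → 13 → 14); aldehyde 5 enters in step 3.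

The three steps most likely to fail:

Step 3 is the largest risk. The spectator lithium alkoxide may interfere at boron, the lithiation may be incomplete or misdirected, and the hindered aryloxy group may lower dr or ee (about 95:5 dr and 90% ee or better are expected from the parent reaction; the enantiomeric purity can be raised by recrystallising 13). The fallback sets out from 4 and comes back at 10. The hydroxyl of 4 is masked with TBSCl and imidazole in DMF to give the silyl ether tert-butyl{3-[3,5-dimethoxy-4-(prop-2-en-1-yloxy)phenyl]propoxy}dimethylsilane F1, so the nucleophile is a plain mono-anion. Lithiation with one equivalent of s-BuLi, transfer to (−)-Ipc2BOMe, BF3·OEt2 and addition to 5 then give the silyl-protected adduct (1R,2R)-1-[4-(benzyloxy)-3,5-dimethoxyphenyl]-2-[4-(3-{[tert-butyl(dimethyl)silyl]oxy}propyl)-2,6-dimethoxyphenoxy]but-3-en-1-ol F2. Bu4NF in THF removes the silyl group and returns 10.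

Step 4 is the second risk. Ozone may attack the trialkoxyarene rings or the benzyl ether, and aldehyde 12 may epimerise or undergo retro-aldol cleavage if it builds up. The fallback sets out from 10 and comes back at 13, separating alkene oxidation from C–C cleavage so that no ozone is used. Catalytic K2OsO4·2H2O with N-methylmorpholine N-oxide in acetone/water dihydroxylates the vinyl group to (1R,2S,3RS)-1-[4-(benzyloxy)-3,5-dimethoxyphenyl]-2-[4-(3-hydroxypropyl)-2,6-dimethoxyphenoxy]butane-1,3,4-triol F3 (both epimers at the new carbinol carbon, same spatial arrangement at C7 and C8). NaIO4 in pH 7 buffered THF/water at 0 °C cleaves its 1,2-diol to 12, and NaBH4 added to the same flask gives 13.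

Step 5 is the third risk. Once the phenol is free, the p-hydroxybenzylic C7–OH can be hydrogenolysed or epimerised through a quinone methide if the Pd/C is acidic. The fallback sets out from 4 and comes back at 14, replacing the benzyl group by a fluoride-labile silyl group. Bought syringaldehyde is silylated (TIPSCl, imidazole, DMF) to 3,5-dimethoxy-4-{[tri(propan-2-yl)silyl]oxy}benzaldehyde F4. Coupling F4 with 4 under the step 3 conditions (NaBO3·4H2O work-up) gives (1R,2R)-1-(3,5-dimethoxy-4-{[tri(propan-2-yl)silyl]oxy}phenyl)-2-[4-(3-hydroxypropyl)-2,6-dimethoxyphenoxy]but-3-en-1-ol F5. Ozonolysis with NaBH4 work-up gives (1R,2R)-1-(3,5-dimethoxy-4-{[tri(propan-2-yl)silyl]oxy}phenyl)-2-[4-(3-hydroxypropyl)-2,6-dimethoxyphenoxy]propane-1,3-diol F6, and Bu4NF buffered with AcOH in THF at 0 °C gives 14 without any hydrogenation.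

**Further compounds**

F1 | step 3 | tert-butyl{3-[3,5-dimethoxy-4-(prop-2-en-1-yloxy)phenyl]propoxy}dimethylsilane | COc1cc(CCCO[Si](C)(C)C(C)(C)C)cc(OC)c1OCC=C
F2 | step 3 | (1R,2R)-1-[4-(benzyloxy)-3,5-dimethoxyphenyl]-2-[4-(3-{[tert-butyl(dimethyl)silyl]oxy}propyl)-2,6-dimethoxyphenoxy]but-3-en-1-ol | COc1cc([C@@H](O)[C@@H](C=C)Oc2c(OC)cc(CCCO[Si](C)(C)C(C)(C)C)cc2OC)cc(OC)c1OCc1ccccc1
F3 | step 4 | (1R,2S,3RS)-1-[4-(benzyloxy)-3,5-dimethoxyphenyl]-2-[4-(3-hydroxypropyl)-2,6-dimethoxyphenoxy]butane-1,3,4-triol | COc1cc([C@@H](O)[C@@H](C(O)CO)Oc2c(OC)cc(CCCO)cc2OC)cc(OC)c1OCc1ccccc1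
F4 | step 5 | 3,5-dimethoxy-4-{[tri(propan-2-yl)silyl]oxy}benzaldehyde | COc1cc(C=O)cc(OC)c1O[Si](C(C)C)(C(C)C)C(C)C
F5 | step 5 | (1R,2R)-1-(3,5-dimethoxy-4-{[tri(propan-2-yl)silyl]oxy}phenyl)-2-[4-(3-hydroxypropyl)-2,6-dimethoxyphenoxy]but-3-en-1-ol | COc1cc([C@@H](O)[C@@H](C=C)Oc2c(OC)cc(CCCO)cc2OC)cc(OC)c1O[Si](C(C)C)(C(C)C)C(C)C
F6 | step 5 | (1R,2R)-1-(3,5-dimethoxy-4-{[tri(propan-2-yl)silyl]oxy}phenyl)-2-[4-(3-hydroxypropyl)-2,6-dimethoxyphenoxy]propane-1,3-diol | COc1cc([C@@H](O)[C@@H](CO)Oc2c(OC)cc(CCCO)cc2OC)cc(OC)c1O[Si](C(C)C)(C(C)C)C(C)C
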